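Rings: A (3-hydroxyphenyl), B (para-phenylene), C (ether oxygen plus OH), D (hydroquinone). The route builds ring B last instead of arylating the ring C phenol. In ring B the aryloxy oxygen on B4 and the ethylene bridge carbon on B1 stand para; a 5-acyl-2-pyrone delivers this 1,4 relationship when its C3=C4–C5=C6 diene adds an oxygen-substituted alkyne and ejects CO2. One thermal operation forms B5–B6 and B3–B4, closes ring B and joins the ring A fragment to the C–D fragment. The precursors are 5-[(3-methoxyphenyl)acetyl]-2-pyrone and the ethynyl ether of the ring C–D bibenzyl phenol, all other phenols being methyl ethers; ketone deoxygenation and demethylation finish the synthesis.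

Key step: step 8

Remark: the target has no stereocentre; 3-(benzyloxy)-4-methoxybenzaldehyde (O-benzylisovanillin) and 2,5-dimethoxybenzyl chloride are taken as purchasable, and ynol ether 16 is treated as too labile to store, so it is made last and used at once.

Step 1
Reactants: 1 coumalic acid
Product: 2 coumaloyl chloride (2-oxo-2H-pyran-5-carbonyl chloride)
Conditions: (COCl)2, DMF (cat.), CH2Cl2, 0 °C → rt; used crude
Reagents that add atoms: oxalyl chloride, O=C(Cl)C(=O)Cl
Why: Acid chloride formation through the chloroiminium species made catalytically from DMF should proceed cleanly because the pyrone lactone is inert to oxalyl chloride and all by-products are gases.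

Step 2
Reactants: 2 coumaloyl chloride; 3 3-methoxybenzyl chloride
Product: 5 5-[(3-methoxyphenyl)acetyl]-2H-pyran-2-one, via (3-methoxybenzyl)zinc chloride 4 (not isolated)
Conditions: 3, Zn dust, LiCl, THF, rt; then 2, Pd(PPh3)4 (cat.), THF, 0 °C → rt
Reagents that add atoms: none
Why: Negishi acylation, in which LiCl-assisted zinc insertion gives a mild, weakly basic benzylzinc reagent and oxidative addition of the acyl chloride to zerovalent palladium, transmetalation and reductive elimination should deliver the ketone faster than any uncatalysed attack on the pyrone ring or on the product.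

Step 3
Reactants: 6 2,5-dimethoxybenzyl chloride
Product: 7 diethyl (2,5-dimethoxybenzyl)phosphonate
Conditions: P(OEt)3 (neat), 140 °C
Reagents that add atoms: triethyl phosphite, CCOP(OCC)OCC
Why: Michaelis–Arbuzov reaction, in which phosphorus displaces the activated benzylic chloride and chloride dealkylates the phosphonium ion, driven by loss of volatile chloroethane.

Step 4
Reactants: 7 diethyl (2,5-dimethoxybenzyl)phosphonate; 8 3-(benzyloxy)-4-methoxybenzaldehyde
Product: 9 2-(benzyloxy)-1-methoxy-4-[(E)-2-(2,5-dimethoxyphenyl)ethenyl]benzene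
Conditions: KOtBu, THF, 0 °C → rt
Reagents that add atoms: none
Why: Horner–Wadsworth–Emmons olefination of a benzylic phosphonate anion with a non-enolisable aromatic aldehyde should give mainly the E-stilbene, whose geometry is of no consequence because the alkene is saturated in the next step.

Step 5
Reactants: 9 2-(benzyloxy)-1-methoxy-4-[(E)-2-(2,5-dimethoxyphenyl)ethenyl]benzene
Product: 10 2-methoxy-5-[2-(2,5-dimethoxyphenyl)ethyl]phenol
Conditions: H2 (1 atm), Pd/C, EtOAc–EtOH, rt
Reagents that add atoms: none
Why: Catalytic hydrogenation should saturate the stilbene C=C and hydrogenolyse the O-benzyl group in one operation while leaving the aryl methyl ethers untouched, which frees only the ring C phenol.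

Step 6
Reactants: 10 2-methoxy-5-[2-(2,5-dimethoxyphenyl)ethyl]phenol; 11 trichloroethylene
Product: 13 2-{[(E)-1,2-dichloroethenyl]oxy}-1-methoxy-4-[2-(2,5-dimethoxyphenyl)ethyl]benzene, via dichloroacetylene 12 (not isolated)
Conditions: K2CO3, DMF, 70 °C, N2, closed vessel
Reagents that add atoms: none
Why: Nucleophilic vinylation of a phenol, in which base dehydrochlorinates trichloroethylene to dichloroacetylene and the phenoxide adds across it in anti fashion, is the known way to aryl (E)-1,2-dichlorovinyl ethers, and the phenol is the only acidic site in 10.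

Step 7
Reactants: 13 2-{[(E)-1,2-dichloroethenyl]oxy}-1-methoxy-4-[2-(2,5-dimethoxyphenyl)ethyl]benzene
Product: 16 2-(ethynyloxy)-1-methoxy-4-[2-(2,5-dimethoxyphenyl)ethyl]benzene, via chloroethynyl ether 14 (not isolated), via lithium aryloxyacetylide 15 (not isolated)
Conditions: n-BuLi (2.3 equiv), THF, −78 → −40 °C; then MeOH, −78 °C; cold neutral work-up, taken up in PhMe and used at once
Reagents that add atoms: none
Why: The known elimination and chlorine–lithium exchange sequence of dichlorovinyl ethers (vinylic deprotonation and loss of LiCl to 14, exchange with the second equivalent to 15, cold protonation) should give the terminal ynol ether faster than ortho-lithiation of the methoxyarenes at −78 °C.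

Step 8
Reactants: 16 2-(ethynyloxy)-1-methoxy-4-[2-(2,5-dimethoxyphenyl)ethyl]benzene; 5 5-[(3-methoxyphenyl)acetyl]-2H-pyran-2-one
Product: 18 1-(4-{5-[2-(2,5-dimethoxyphenyl)ethyl]-2-methoxyphenoxy}phenyl)-2-(3-methoxyphenyl)ethan-1-one, via bicyclic lactone adduct 17 (not isolated)
Conditions: 5 (1.5 equiv), PhMe, 100 °C, Ar, sealed tube; 16 added slowly as a dry PhMe solution
Reagents that add atoms: none
Why: Proposed new method: the diene C3=C4–C5=C6 of 5, made electron-poor by the 5-acyl group and the lactone carbonyl, should add the electron-rich triple bond of 16 in an asynchronous inverse-demand [4+2] cycloaddition in which the nucleophilic terminal alkyne carbon bonds to C6 ahead of the oxygen-bearing carbon bonding to C3, and the bridged lactone 17 then expels CO2 by retro-[4+2] to give the arene directly. The closest known reaction type is the inverse-electron-demand Diels–Alder reaction of coumalate esters with ketene acetals and enol ethers followed by decarboxylation, together with the general thermal pyrone–alkyne cycloaddition with CO2 extrusion. Ring B is closed by an intermolecular [4+2] cycloaddition that forms B5–B6 and B3–B4 in one event, four ring atoms coming from the pyrone and two from the alkyne, and it becomes aromatic as soon as the CO2 bridge leaves, so no elimination step can cost the aryloxy group. No stereocentre is created in 18, since the two bridgehead centres of racemic 17 vanish on CO2 loss. The step needs para over meta orientation and [4+2] over [2+2] addition at C5=C6; both should follow from the match between the polarised ynol ether terminus and C6, the β-carbon of the enone and δ-carbon of the dienoate, and from running the reaction thermally without Lewis acid. Because the oxygen substituent is an aryl group, the retro-ene path by which alkyl ynol ethers break down to ketenes on heating is closed, and slow addition keeps the ynol ether dilute against self-oligomerisation.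

Step 9
Reactants: 18 1-(4-{5-[2-(2,5-dimethoxyphenyl)ethyl]-2-methoxyphenoxy}phenyl)-2-(3-methoxyphenyl)ethan-1-one
Product: 19 4-[2-(2,5-dimethoxyphenyl)ethyl]-1-methoxy-2-{4-[2-(3-methoxyphenyl)ethyl]phenoxy}benzene
Conditions: Et3SiH (4 equiv), CF3CO2H, rt → 50 °C
Reagents that add atoms: none
Why: Ionic hydrogenation (Kursanov–Parnes reduction) should take the aryl ketone to CH2 by protonation and hydride transfer, ionisation of the benzylic alcohol to a cation stabilised by the para aryloxy group of ring B, and a second hydride transfer, with the aryl ethers inert.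

Step 10
Reactants: 19 4-[2-(2,5-dimethoxyphenyl)ethyl]-1-methoxy-2-{4-[2-(3-methoxyphenyl)ethyl]phenoxy}benzene
Product: 20 2-(2-{4-hydroxy-3-[4-(2-(3-hydroxyphenyl)ethyl)phenoxy]phenyl}ethyl)benzene-1,4-diol (CNP0300581.0)
Conditions: BBr3 (8 equiv), CH2Cl2, −78 °C → rt; then degassed H2O, 0 °C
Reagents that add atoms: none
Why: Lewis acid demethylation, in which each methoxy oxygen binds boron and bromide attacks the methyl carbon by SN2, should cleave all four methyl ethers while the diaryl ether, having no sp3 carbon on oxygen, survives.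

Compound list
1 | coumalic acid (2-oxo-2H-pyran-5-carboxylic acid) | O=C(O)C1=COC(=O)C=C1 | starting material
2 | coumaloyl chloride (2-oxo-2H-pyran-5-carbonyl chloride) | O=C(Cl)C1=COC(=O)C=C1 | intermediate
3 | 3-methoxybenzyl chloride | COc1cccc(CCl)c1 | starting material
4 | (3-methoxybenzyl)zinc chloride | COc1cccc(C[Zn]Cl)c1 | intermediate (not isolated)
5 | 5-[(3-methoxyphenyl)acetyl]-2H-pyran-2-one | COc1cccc(CC(=O)C2=COC(=O)C=C2)c1 | intermediate
6 | 2,5-dimethoxybenzyl chloride | COc1ccc(OC)c(CCl)c1 | starting material
7 | diethyl (2,5-dimethoxybenzyl)phosphonate | CCOP(=O)(Cc1cc(OC)ccc1OC)OCC | intermediate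
8 | 3-(benzyloxy)-4-methoxybenzaldehyde | COc1ccc(C=O)cc1OCc1ccccc1 | starting material
9 | 2-(benzyloxy)-1-methoxy-4-[(E)-2-(2,5-dimethoxyphenyl)ethenyl]benzene | COc1ccc(/C=C/c2cc(OC)ccc2OC)cc1OCc1ccccc1 | intermediate
10 | 2-methoxy-5-[2-(2,5-dimethoxyphenyl)ethyl]phenol | COc1ccc(CCc2cc(OC)ccc2OC)cc1O | intermediate
11 | trichloroethylene | ClC=C(Cl)Cl | starting material
12 | dichloroacetylene | ClC#CCl | intermediate (not isolated)
13 | 2-{[(E)-1,2-dichloroethenyl]oxy}-1-methoxy-4-[2-(2,5-dimethoxyphenyl)ethyl]benzene | Cl/C=C(/Cl)Oc1cc(CCc2cc(OC)ccc2OC)ccc1OC | intermediate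
14 | 2-[(chloroethynyl)oxy]-1-methoxy-4-[2-(2,5-dimethoxyphenyl)ethyl]benzene | ClC#COc1cc(CCc2cc(OC)ccc2OC)ccc1OC | intermediate (not isolated)
15 | lithium ({5-[2-(2,5-dimethoxyphenyl)ethyl]-2-methoxyphenoxy}ethynide) | [Li]C#COc1cc(CCc2cc(OC)ccc2OC)ccc1OC | intermediate (not isolated)
16 | 2-(ethynyloxy)-1-methoxy-4-[2-(2,5-dimethoxyphenyl)ethyl]benzene | C#COc1cc(CCc2cc(OC)ccc2OC)ccc1OC | intermediate
17 | racemic 5-{5-[2-(2,5-dimethoxyphenyl)ethyl]-2-methoxyphenoxy}-7-[(3-methoxyphenyl)acetyl]-2-oxabicyclo[2.2.2]octa-5,7-dien-3-one (relative configuration of the two bridgeheads fixed by the bicycle) | O=C1OC2C=C(Oc3cc(CCc4cc(OC)ccc4OC)ccc3OC)C1C=C2C(=O)Cc1cccc(OC)c1 | intermediate (not isolated)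
18 | 1-(4-{5-[2-(2,5-dimethoxyphenyl)ethyl]-2-methoxyphenoxy}phenyl)-2-(3-methoxyphenyl)ethan-1-one | COc1cccc(CC(=O)c2ccc(Oc3cc(CCc4cc(OC)ccc4OC)ccc3OC)cc2)c1 | intermediate
19 | 4-[2-(2,5-dimethoxyphenyl)ethyl]-1-methoxy-2-{4-[2-(3-methoxyphenyl)ethyl]phenoxy}benzene | COc1cccc(CCc2ccc(Oc3cc(CCc4cc(OC)ccc4OC)ccc3OC)cc2)c1 | intermediate
20 | 2-(2-{4-hydroxy-3-[4-(2-(3-hydroxyphenyl)ethyl)phenoxy]phenyl}ethyl)benzene-1,4-diol (CNP0300581.0) | Oc1cccc(CCc2ccc(Oc3cc(CCc4cc(O)ccc4O)ccc3O)cc2)c1 | target

Total step count: 10 steps.
Longest linear sequence: 8 steps (steps 3, 4, 5, 6, 7, 8, 9 and 10, from 6 to 20); steps 1 and 2 form the two-step pyrone branch.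

Steps most likely to fail

1. Step 8 (proposed new method). The ynol ether may oligomerise or be hydrated faster than it is taken up by the pyrone, or it may add with the reverse orientation or in a [2+2] or hetero-[4+2] sense across the C5=C6–C=O unit. The fallback uses known chemistry only and sets out from phenol 10. SNAr with 4-fluorobenzaldehyde (K2CO3, DMF, 130 °C) should give 4-{5-[2-(2,5-dimethoxyphenyl)ethyl]-2-methoxyphenoxy}benzaldehyde F1. Horner–Wadsworth–Emmons olefination of F1 with commercial diethyl (3-methoxybenzyl)phosphonate (KOtBu, THF) should give 4-[2-(2,5-dimethoxyphenyl)ethyl]-1-methoxy-2-{4-[(E)-2-(3-methoxyphenyl)ethenyl]phenoxy}benzene F2. Hydrogenation of F2 (H2, Pd/C, EtOAc) comes back to the route at 19, which then goes through step 10.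

2. Step 7. The terminal aryl ynol ether may be lost through oligomerisation or adventitious hydration during work-up and concentration, or ring lithiation may compete with the exchange sequence. The fallback sets out from 13, which is taken to acetylide 15 as in step 7. Quenching 15 with Me3SiCl instead of MeOH should give the storable C-silyl ynol ether ({5-[2-(2,5-dimethoxyphenyl)ethyl]-2-methoxyphenoxy}ethynyl)trimethylsilane F3. Heating F3 with 5 (xylene, 130–150 °C) should pass through the silylated bicyclic lactone 5-{5-[2-(2,5-dimethoxyphenyl)ethyl]-2-methoxyphenoxy}-7-[(3-methoxyphenyl)acetyl]-6-(trimethylsilyl)-2-oxabicyclo[2.2.2]octa-5,7-dien-3-one F4 (not isolated) to 1-(4-{5-[2-(2,5-dimethoxyphenyl)ethyl]-2-methoxyphenoxy}-3-(trimethylsilyl)phenyl)-2-(3-methoxyphenyl)ethan-1-one F5. The silyl group reinforces the alkyne polarisation (β-silicon effect) at the cost of some steric hindrance. Under the Et3SiH/CF3CO2H conditions of step 9, ipso-protodesilylation ortho to the aryloxy group and carbonyl reduction should occur together, coming back to the route at 19.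

3. Step 2. The benzylzinc reagent may add to the pyrone ring (C6 or the lactone carbonyl) or homocouple, and the acidic methylene of the product may be enolised and O-acylated by remaining acid chloride. The fallback sets out from zinc reagent 4, which is quenched with Bu3SnCl to give tributyl(3-methoxybenzyl)stannane F6. Stille acylation of F6 with acid chloride 2 (PdCl2(PPh3)2 cat., CHCl3, 65 °C) under neutral, non-basic conditions comes back to the route at 5.

Further compounds
F1 | step 8 | 4-{5-[2-(2,5-dimethoxyphenyl)ethyl]-2-methoxyphenoxy}benzaldehyde | O=Cc1ccc(Oc2cc(CCc3cc(OC)ccc3OC)ccc2OC)cc1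
F2 | step 8 | 4-[2-(2,5-dimethoxyphenyl)ethyl]-1-methoxy-2-{4-[(E)-2-(3-methoxyphenyl)ethenyl]phenoxy}benzene | COc1cccc(/C=C/c2ccc(Oc3cc(CCc4cc(OC)ccc4OC)ccc3OC)cc2)c1
F3 | step 7 | ({5-[2-(2,5-dimethoxyphenyl)ethyl]-2-methoxyphenoxy}ethynyl)trimethylsilane | C[Si](C)(C)C#COc1cc(CCc2cc(OC)ccc2OC)ccc1OC
F4 | step 7 | racemic 5-{5-[2-(2,5-dimethoxyphenyl)ethyl]-2-methoxyphenoxy}-7-[(3-methoxyphenyl)acetyl]-6-(trimethylsilyl)-2-oxabicyclo[2.2.2]octa-5,7-dien-3-one (not isolated) | O=C1OC2C([Si](C)(C)C)=C(Oc3cc(CCc4cc(OC)ccc4OC)ccc3OC)C1C=C2C(=O)Cc1cccc(OC)c1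
F5 | step 7 | 1-(4-{5-[2-(2,5-dimethoxyphenyl)ethyl]-2-methoxyphenoxy}-3-(trimethylsilyl)phenyl)-2-(3-methoxyphenyl)ethan-1-one | COc1cccc(CC(=O)c2ccc(Oc3cc(CCc4cc(OC)ccc4OC)ccc3OC)c([Si](C)(C)C)c2)c1
F6 | step 2 | tributyl(3-methoxybenzyl)stannane | CCCC[Sn](CCCC)(CCCC)Cc1cccc(OC)c1
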